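**Retrosynthetic overview**

1. Numbering: C1–C2–C3 is the propanoic acid chain on quaternary C10 (methyl C20). C5 carries the isopropenyl group (C4, =C18H2, methyl C19). Then C6H2, C7 (C=O), arene C8, C9, C11, C12, C13 (isopropyl), C14. Ring B is C5–C6–C7–C8–C9–C10 and ring C is the arene.
2. Feature used: the ring B bond C5–C10 joins both stereocentres and holds C1 and C4 cis. Tying C18 to C1 through an ester oxygen makes that bond the σ-bond of a [3,3] shift that also erases the tether.
3. Target 37 ⇐ (arene deprotection via the quinone, C7 oxidation, C1 to C1–C2–C3 extension) ring B acid 26 ⇐ Ireland–Claisen ring contraction ⇐ (Z)-benzo-fused ten-membered allylic lactone 22.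
4. Lactone 22 ⇐ macrolactonisation of seco acid 20 ⇐ Still–Gennari olefination (Z-C4=C5), Pd-catalysed zinc-enolate arylation (C9–C10), Noyori hydrogenation (C7) ⇐ 1,2,4-trimethoxybenzene.
5. Ring order: ring C is bought as the arene, the ten-membered lactone is closed second, and ring B is formed last by contraction of that lactone.

Key step: step 13

Remark (assumptions): C10 is formed without control in step 7, so compounds 13 to 22 are carried as C10 epimers that converge at enolate 23. The sense of the C7 to C5/C10 relay in step 13 is assumed as modelled there; because C7 ends as a ketone, the (R)-BINAP series would give the same target if the relay ran the other way.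

**Route**

Step 1
Reactants: 1 1,2,4-trimethoxybenzene; 2 acetone
Product: 4 2-(2,3,6-trimethoxyphenyl)propan-2-ol, via 2,3,6-trimethoxyphenyllithium 3 (not isolated)
Conditions: n-BuLi, THF, 0 °C; then 2, −78 °C to rt; H2O
Reagents that add atoms: n-butyllithium, [Li]CCCC (lithium held only in intermediate 3)
Why: Directed ortho-lithiation occurs at the ring position flanked by two methoxy groups (the future C13), and the aryllithium adds 1,2 to acetone to give the tertiary benzylic alcohol.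

Step 2
Reactants: 4 2-(2,3,6-trimethoxyphenyl)propan-2-ol
Product: 5 1,2,4-trimethoxy-3-(propan-2-yl)benzene
Conditions: Et3SiH, CF3CO2H, CH2Cl2, 0 °C to rt
Reagents that add atoms: none
Why: Ionic hydrogenation: acid ionises the tertiary benzylic alcohol to a cation stabilised by the two ortho methoxy groups, and triethylsilane reduces it to the isopropyl group.

Step 3
Reactants: 5 1,2,4-trimethoxy-3-(propan-2-yl)benzene; 6 methyl 3-chloro-3-oxopropanoate
Product: 7 methyl 3-oxo-3-[2,4,5-trimethoxy-3-(propan-2-yl)phenyl]propanoate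
Conditions: SnCl4, CH2Cl2, −20 to 0 °C
Reagents that add atoms: none
Why: Friedel–Crafts acylation should take the free position para to the C12 and ortho to the C14 methoxy group (C8), since the other free position has only one ortho methoxy donor, and SnCl4 is mild enough to leave the methyl ethers intact.

Step 4
Reactants: 7 methyl 3-oxo-3-[2,4,5-trimethoxy-3-(propan-2-yl)phenyl]propanoate
Product: 8 methyl (3R)-3-hydroxy-3-[2,4,5-trimethoxy-3-(propan-2-yl)phenyl]propanoate
Conditions: H2 (50 atm), RuCl2[(S)-BINAP] (0.5 mol%; BINAP = 2,2'-bis(diphenylphosphino)-1,1'-binaphthyl), MeOH, 50 °C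
Reagents that add atoms: none
Why: Noyori asymmetric hydrogenation of the β-keto ester runs through the ester-chelated ketone on ruthenium, and the (S)-BINAP ligand is chosen to deliver hydride to the face that gives the (R)-carbinol at C7, the only controlled stereocentre carried into the key step (configuration to be confirmed before going on).

Step 5
Reactants: 8 methyl (3R)-3-hydroxy-3-[2,4,5-trimethoxy-3-(propan-2-yl)phenyl]propanoate
Product: 9 methyl (3R)-3-[(tert-butyldimethylsilyl)oxy]-3-[2,4,5-trimethoxy-3-(propan-2-yl)phenyl]propanoate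
Conditions: t-BuMe2SiCl, imidazole, DMF, rt
Reagents that add atoms: tert-butyldimethylsilyl chloride, CC(C)(C)[Si](C)(C)Cl
Why: Imidazole-mediated silyl transfer masks the C7 hydroxyl as the ether that later steers the rearrangement, with no base strong enough for β-elimination of the hydroxy ester.

Step 6
Reactants: 9 methyl (3R)-3-[(tert-butyldimethylsilyl)oxy]-3-[2,4,5-trimethoxy-3-(propan-2-yl)phenyl]propanoate
Product: 10 methyl (3R)-3-[2-bromo-3,4,6-trimethoxy-5-(propan-2-yl)phenyl]-3-[(tert-butyldimethylsilyl)oxy]propanoate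
Conditions: N-bromosuccinimide, MeCN, 0 °C, dark
Reagents that add atoms: N-bromosuccinimide, BrN1C(=O)CCC1=O
Why: Electrophilic aromatic bromination can only take the last free ring position (C9), which is activated by the ortho C11 methoxy group, and polar dark conditions avoid radical bromination at benzylic hydrogens.

Step 7
Reactants: 10 methyl (3R)-3-[2-bromo-3,4,6-trimethoxy-5-(propan-2-yl)phenyl]-3-[(tert-butyldimethylsilyl)oxy]propanoate; 11 tert-butyl 2-bromopropanoate
Product: 13 methyl (3R)-3-{2-[(2RS)-1-tert-butoxy-1-oxopropan-2-yl]-3,4,6-trimethoxy-5-(propan-2-yl)phenyl}-3-[(tert-butyldimethylsilyl)oxy]propanoate (C10 epimers), via bromozinc enolate 12 (not isolated)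
Conditions: 11, Zn dust (Me3SiCl-activated), THF, rt; then 10, Pd(dba)2 (bis(dibenzylideneacetone)palladium, 5 mol%), P(t-Bu)3 (5 mol%), THF, 65 °C
Reagents that add atoms: zinc, [Zn] (held only in intermediate 12)
Why: Palladium-catalysed α-arylation of a Reformatsky (zinc) ester enolate forms C9–C10; the weakly basic zinc enolate leaves the methyl ester and its β-silyloxy group untouched, the bulky electron-rich phosphine allows oxidative addition and reductive elimination at the doubly ortho-substituted bromide, and C10 forms as both epimers, which is harmless because this centre becomes trigonal in step 13.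

Step 8
Reactants: 13 methyl (3R)-3-{2-[(2RS)-1-tert-butoxy-1-oxopropan-2-yl]-3,4,6-trimethoxy-5-(propan-2-yl)phenyl}-3-[(tert-butyldimethylsilyl)oxy]propanoate
Product: 14 tert-butyl (2RS)-2-{2-[(1R)-1-[(tert-butyldimethylsilyl)oxy]-3-oxopropyl]-3,5,6-trimethoxy-4-(propan-2-yl)phenyl}propanoate
Conditions: i-Bu2AlH (1.1 equiv), CH2Cl2, −78 °C; MeOH, aq. Rochelle salt
Reagents that add atoms: none
Why: Partial reduction with one equivalent of i-Bu2AlH at −78 °C stops at the aluminium hemiacetal of the unhindered methyl ester, which gives the aldehyde (C5) on work-up, while the hindered tert-butyl ester is not attacked.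

Step 9
Reactants: 14 tert-butyl (2RS)-2-{2-[(1R)-1-[(tert-butyldimethylsilyl)oxy]-3-oxopropyl]-3,5,6-trimethoxy-4-(propan-2-yl)phenyl}propanoate; 15 methyl 2-[bis(2,2,2-trifluoroethoxy)phosphoryl]propanoate
Product: 17 tert-butyl (2RS)-2-{2-[(1R,3Z)-1-[(tert-butyldimethylsilyl)oxy]-5-methoxy-4-methyl-5-oxopent-3-en-1-yl]-3,5,6-trimethoxy-4-(propan-2-yl)phenyl}propanoate, via potassium phosphonate carbanion 16 (not isolated)
Conditions: 15, KN(SiMe3)2, 18-crown-6, THF, −78 °C; then 14, −78 °C
Reagents that add atoms: potassium bis(trimethylsilyl)amide, C[Si](C)(C)[N-][Si](C)(C)C.[K+] (potassium held only in intermediate 16)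
Why: Still–Gennari olefination: the electron-poor bis(trifluoroethyl) phosphonate under dissociating conditions (potassium counter-ion, crown ether) eliminates fast from the kinetically formed adduct and so gives the (Z)-trisubstituted enoate, with the ester carbon (C18) cis to C6.

Step 10
Reactants: 17 tert-butyl (2RS)-2-{2-[(1R,3Z)-1-[(tert-butyldimethylsilyl)oxy]-5-methoxy-4-methyl-5-oxopent-3-en-1-yl]-3,5,6-trimethoxy-4-(propan-2-yl)phenyl}propanoate
Product: 18 tert-butyl (2RS)-2-{2-[(1R,3Z)-1-[(tert-butyldimethylsilyl)oxy]-5-hydroxy-4-methylpent-3-en-1-yl]-3,5,6-trimethoxy-4-(propan-2-yl)phenyl}propanoate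
Conditions: i-Bu2AlH (2.3 equiv), CH2Cl2, −78 °C; aq. Rochelle salt
Reagents that add atoms: none
Why: 1,2-Reduction of the conjugated methyl ester by two hydride equivalents of i-Bu2AlH gives the (Z)-allylic alcohol (C18) without changing the alkene geometry or attacking the tert-butyl ester.

Step 11
Reactants: 18 tert-butyl (2RS)-2-{2-[(1R,3Z)-1-[(tert-butyldimethylsilyl)oxy]-5-hydroxy-4-methylpent-3-en-1-yl]-3,5,6-trimethoxy-4-(propan-2-yl)phenyl}propanoate
Product: 20 (2RS)-2-{2-[(1R,3Z)-1-[(tert-butyldimethylsilyl)oxy]-5-hydroxy-4-methylpent-3-en-1-yl]-3,5,6-trimethoxy-4-(propan-2-yl)phenyl}propanoic acid, via bis(trimethylsilyl) derivative 19 (not isolated)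
Conditions: Me3SiOTf, 2,6-lutidine, CH2Cl2, 0 °C; then K2CO3, MeOH/H2O, 0 °C; pH 4 buffer
Reagents that add atoms: trimethylsilyl trifluoromethanesulfonate, C[Si](C)(C)OS(=O)(=O)C(F)(F)F (silicon held only in intermediate 19)
Why: Silyl triflate cleavage of the tert-butyl ester (O-silylation, loss of 2-methylpropene) under 2,6-lutidine buffering avoids the protic acid that would ionise the electron-rich benzylic C7 silyl ether, and mild methanolysis then removes the trimethylsilyl ester and the transient primary trimethylsilyl ether.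

Step 12
Reactants: 20 (2RS)-2-{2-[(1R,3Z)-1-[(tert-butyldimethylsilyl)oxy]-5-hydroxy-4-methylpent-3-en-1-yl]-3,5,6-trimethoxy-4-(propan-2-yl)phenyl}propanoic acid
Product: 22 (5Z,8R)-8-[(tert-butyldimethylsilyl)oxy]-9,11,12-trimethoxy-1,5-dimethyl-10-(propan-2-yl)-1,4,7,8-tetrahydro-3-benzoxecin-2-one (ten-membered lactone C10H(CH3)–C1(=O)–O–C18H2–C4(CH3)=C5H–C6H2–C7H(OSi)–C8=C9; C10 epimers), via mixed anhydride 21 (not isolated)
Conditions: 2,4,6-Cl3C6H2COCl, Et3N, THF, rt; then slow addition to DMAP, toluene, 80 °C, high dilution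
Reagents that add atoms: 2,4,6-trichlorobenzoyl chloride, O=C(Cl)c1c(Cl)cc(Cl)cc1Cl (held only in intermediate 21)
Why: Yamaguchi macrolactonisation: the mixed 2,4,6-trichlorobenzoic anhydride is added slowly to DMAP at high dilution, and the benzo fusion together with the (Z)-alkene gives two cis elements that pre-organise the chain for closure of the ten-membered ring, both C10 epimers being usable.

Step 13
Reactants: 22 (5Z,8R)-8-[(tert-butyldimethylsilyl)oxy]-9,11,12-trimethoxy-1,5-dimethyl-10-(propan-2-yl)-1,4,7,8-tetrahydro-3-benzoxecin-2-one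
Product: 26 (1R,2S,4R)-4-[(tert-butyldimethylsilyl)oxy]-5,7,8-trimethoxy-1-methyl-6-(propan-2-yl)-2-(prop-1-en-2-yl)-1,2,3,4-tetrahydronaphthalene-1-carboxylic acid, via potassium enolate 23 (not isolated), via silyl ketene acetal 24 (not isolated), via trimethylsilyl ester 25 (not isolated)
Conditions: KN(SiMe3)2, THF, −78 °C; Me3SiCl/Et3N, −78 °C to rt; toluene, 90 °C; then H2O/THF, pH 4 buffer
Reagents that add atoms: potassium bis(trimethylsilyl)amide, C[Si](C)(C)[N-][Si](C)(C)C.[K+] (potassium held only in intermediate 23); trimethylsilyl chloride, C[Si](C)(C)Cl (silicon held only in intermediates 24 and 25)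
Why: Deprotonation at C10 (benzylic and α to the lactone carbonyl) and O-silylation give the cyclic silyl ketene acetal 24, in which the ten-membered ring holds C9 and the ring oxygen cis on C10=C1, and the Ireland–Claisen [3,3] shift of the array C10=C1–O–C18–C4=C5 then forms C10–C5 while O–C18 breaks. This is the ring-contracting ester-enolate Claisen rearrangement known for macrolactones, the oxa-analogue of the cyclodeca-1,5-diene to 1,2-divinylcyclohexane Cope contraction. Ring B (C5, C6, C7, C8, C9, C10) closes transannularly across the lactone, 6-exo-trig at both trigonal termini, and C1, O, C18 and C4 are extruded as the carboxyl and isopropenyl groups. Because the ring-cis ketene acetal and the (Z)-C4=C5 alkene both place their tether atoms (C9, C6) on inner positions, a chair is impossible and the boat-like transition state eclipses C1 with C4 across the new bond, so C5 and C10 form with C1 and C4 cis (C20 cis to H5). The absolute sense comes from C7: A(1,3) strain with the C14 methoxy group should hold the silyloxy group pseudoaxial, and the C1–O–C18–C4 bridge should then span the opposite face of the nascent ring, giving (5S,10R) from (7R). The step needs O-silylation before the enolate can collapse to a ketene, which silylation at −78 °C of the fully substituted, aryl-flanked enolate carbon with no β-leaving group should secure.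

Step 14
Reactants: 26 (1R,2S,4R)-4-[(tert-butyldimethylsilyl)oxy]-5,7,8-trimethoxy-1-methyl-6-(propan-2-yl)-2-(prop-1-en-2-yl)-1,2,3,4-tetrahydronaphthalene-1-carboxylic acid
Product: 27 [(1R,2S,4R)-4-[(tert-butyldimethylsilyl)oxy]-5,7,8-trimethoxy-1-methyl-6-(propan-2-yl)-2-(prop-1-en-2-yl)-1,2,3,4-tetrahydronaphthalen-1-yl]methanol
Conditions: LiAlH4, THF, 0 °C to reflux; aq. NaOH work-up
Reagents that add atoms: none
Why: LiAlH4 reduces the hindered carboxylic acid to the neopentyl-type primary alcohol (C1), and the silyl ether, aryl ethers and isolated alkene are inert to hydride.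

Step 15
Reactants: 27 [(1R,2S,4R)-4-[(tert-butyldimethylsilyl)oxy]-5,7,8-trimethoxy-1-methyl-6-(propan-2-yl)-2-(prop-1-en-2-yl)-1,2,3,4-tetrahydronaphthalen-1-yl]methanol
Product: 28 (1R,2S,4R)-4-[(tert-butyldimethylsilyl)oxy]-5,7,8-trimethoxy-1-methyl-6-(propan-2-yl)-2-(prop-1-en-2-yl)-1,2,3,4-tetrahydronaphthalene-1-carbaldehyde
Conditions: Dess–Martin periodinane, NaHCO3, CH2Cl2, rt
Reagents that add atoms: none
Why: Dess–Martin oxidation gives the aldehyde under buffered neutral conditions, and because C10 is quaternary the aldehyde can neither enolise nor epimerise.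

Step 16
Reactants: 28 (1R,2S,4R)-4-[(tert-butyldimethylsilyl)oxy]-5,7,8-trimethoxy-1-methyl-6-(propan-2-yl)-2-(prop-1-en-2-yl)-1,2,3,4-tetrahydronaphthalene-1-carbaldehyde; 29 trimethyl phosphonoacetate
Product: 31 methyl (2E)-3-[(1R,2S,4R)-4-[(tert-butyldimethylsilyl)oxy]-5,7,8-trimethoxy-1-methyl-6-(propan-2-yl)-2-(prop-1-en-2-yl)-1,2,3,4-tetrahydronaphthalen-1-yl]prop-2-enoate, via sodium phosphonate carbanion 30 (not isolated)
Conditions: 29, NaH, THF, 0 °C; then 28, rt to 50 °C
Reagents that add atoms: sodium hydride, [Na+].[H-] (sodium held only in intermediate 30)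
Why: Horner–Wadsworth–Emmons olefination of the non-enolisable aldehyde with the phosphonoacetate anion adds C2 and C3 as the (E)-enoate.

Step 17
Reactants: 31 methyl (2E)-3-[(1R,2S,4R)-4-[(tert-butyldimethylsilyl)oxy]-5,7,8-trimethoxy-1-methyl-6-(propan-2-yl)-2-(prop-1-en-2-yl)-1,2,3,4-tetrahydronaphthalen-1-yl]prop-2-enoate
Product: 32 methyl 3-[(1R,2S,4R)-4-[(tert-butyldimethylsilyl)oxy]-5,7,8-trimethoxy-1-methyl-6-(propan-2-yl)-2-(prop-1-en-2-yl)-1,2,3,4-tetrahydronaphthalen-1-yl]propanoate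
Conditions: [(Ph3P)CuH]6, toluene, rt to 40 °C; aq. NH4Cl
Reagents that add atoms: none
Why: Conjugate (1,4) hydride transfer from the phosphine copper hydride cluster reduces only the electron-poor enoate C=C and leaves the isopropenyl group intact, and protonation of the copper enolate gives the saturated ester.

Step 18
Reactants: 32 methyl 3-[(1R,2S,4R)-4-[(tert-butyldimethylsilyl)oxy]-5,7,8-trimethoxy-1-methyl-6-(propan-2-yl)-2-(prop-1-en-2-yl)-1,2,3,4-tetrahydronaphthalen-1-yl]propanoate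
Product: 33 methyl 3-[(1R,2S,4R)-4-hydroxy-5,7,8-trimethoxy-1-methyl-6-(propan-2-yl)-2-(prop-1-en-2-yl)-1,2,3,4-tetrahydronaphthalen-1-yl]propanoate
Conditions: Bu4NF, AcOH, THF, rt to 40 °C
Reagents that add atoms: none
Why: Fluoride-mediated desilylation (Si–F bond formation) frees the C7 alcohol, with acetic acid buffering to protect the methyl ester from hydroxide.

Step 19
Reactants: 33 methyl 3-[(1R,2S,4R)-4-hydroxy-5,7,8-trimethoxy-1-methyl-6-(propan-2-yl)-2-(prop-1-en-2-yl)-1,2,3,4-tetrahydronaphthalen-1-yl]propanoate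
Product: 34 methyl 3-[(1R,2S)-5,7,8-trimethoxy-1-methyl-4-oxo-6-(propan-2-yl)-2-(prop-1-en-2-yl)-1,2,3,4-tetrahydronaphthalen-1-yl]propanoate
Conditions: Dess–Martin periodinane, NaHCO3, CH2Cl2, rt
Reagents that add atoms: none
Why: Dess–Martin oxidation of the benzylic secondary alcohol gives the aryl ketone at C7 and removes the stereocentre that served only as the control element.

Step 20
Reactants: 34 methyl 3-[(1R,2S)-5,7,8-trimethoxy-1-methyl-4-oxo-6-(propan-2-yl)-2-(prop-1-en-2-yl)-1,2,3,4-tetrahydronaphthalen-1-yl]propanoate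
Product: 35 3-[(1R,2S)-5,7-dihydroxy-8-methoxy-1-methyl-4-oxo-6-(propan-2-yl)-2-(prop-1-en-2-yl)-1,2,3,4-tetrahydronaphthalen-1-yl]propanoic acid
Conditions: NaSEt, DMF, 110 °C, argon; then cold dilute HCl to pH 4
Reagents that add atoms: none
Why: Thiolate SN2 attack at methyl carbon cleaves the methyl ester and the two methyl ethers whose phenoxides are conjugated with the C7 ketone (C14 ortho, C12 para), the C11 ether being expected to survive, under non-acidic conditions that spare the isopropenyl group.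

Step 21
Reactants: 35 3-[(1R,2S)-5,7-dihydroxy-8-methoxy-1-methyl-4-oxo-6-(propan-2-yl)-2-(prop-1-en-2-yl)-1,2,3,4-tetrahydronaphthalen-1-yl]propanoic acid
Product: 36 3-[(1R,2S)-7-hydroxy-1-methyl-4,5,8-trioxo-6-(propan-2-yl)-2-(prop-1-en-2-yl)-1,2,3,4,5,8-hexahydronaphthalen-1-yl]propanoic acid
Conditions: PhI(OAc)2, MeCN/H2O, 0 °C
Reagents that add atoms: water, O
Why: Oxidative demethylation of the para-methoxyphenol (C14–OH para to C11–OMe) by PhI(OAc)2 in aqueous acetonitrile passes through the quinone hemiketal, which loses methanol to give the 12-hydroxy-11,14-quinone, and any fully demethylated triol carried over from step 20 is oxidised to the same quinone.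

Step 22
Reactants: 36 3-[(1R,2S)-7-hydroxy-1-methyl-4,5,8-trioxo-6-(propan-2-yl)-2-(prop-1-en-2-yl)-1,2,3,4,5,8-hexahydronaphthalen-1-yl]propanoic acid
Product: 37 3-[(1R,2S)-5,7,8-trihydroxy-1-methyl-4-oxo-6-(propan-2-yl)-2-(prop-1-en-2-yl)-1,2,3,4-tetrahydronaphthalen-1-yl]propanoic acid (CNP0198818.2)
Conditions: Na2S2O4, EtOAc/H2O, rt, argon
Reagents that add atoms: none
Why: Two-electron reduction of the hydroxyquinone by dithionite under argon gives the 11,12,14-trihydroxyarene without touching the C7 ketone and without acid, which would add the C11 phenol to the isopropenyl group.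

**Compound list**

1 | 1,2,4-trimethoxybenzene | COc1ccc(OC)c(OC)c1 | starting material
2 | acetone | CC(C)=O | starting material
3 | 2,3,6-trimethoxyphenyllithium | [Li]c1c(OC)ccc(OC)c1OC | intermediate (not isolated)
4 | 2-(2,3,6-trimethoxyphenyl)propan-2-ol | COc1ccc(OC)c(OC)c1C(C)(C)O | intermediate
5 | 1,2,4-trimethoxy-3-(propan-2-yl)benzene | COc1ccc(OC)c(OC)c1C(C)C | intermediate
6 | methyl 3-chloro-3-oxopropanoate | COC(=O)CC(Cl)=O | starting material
7 | methyl 3-oxo-3-[2,4,5-trimethoxy-3-(propan-2-yl)phenyl]propanoate | COC(=O)CC(=O)c1cc(OC)c(OC)c(C(C)C)c1OC | intermediate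
8 | methyl (3R)-3-hydroxy-3-[2,4,5-trimethoxy-3-(propan-2-yl)phenyl]propanoate | COC(=O)C[C@@H](O)c1cc(OC)c(OC)c(C(C)C)c1OC | intermediate
9 | methyl (3R)-3-[(tert-butyldimethylsilyl)oxy]-3-[2,4,5-trimethoxy-3-(propan-2-yl)phenyl]propanoate | COC(=O)C[C@@H](O[Si](C)(C)C(C)(C)C)c1cc(OC)c(OC)c(C(C)C)c1OC | intermediate
10 | methyl (3R)-3-[2-bromo-3,4,6-trimethoxy-5-(propan-2-yl)phenyl]-3-[(tert-butyldimethylsilyl)oxy]propanoate | COC(=O)C[C@@H](O[Si](C)(C)C(C)(C)C)c1c(Br)c(OC)c(OC)c(C(C)C)c1OC | intermediate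
11 | tert-butyl 2-bromopropanoate (racemic) | CC(Br)C(=O)OC(C)(C)C | starting material
12 | bromozinc enolate of tert-butyl propanoate (Reformatsky reagent) | CC([Zn]Br)C(=O)OC(C)(C)C | intermediate (not isolated)
13 | methyl (3R)-3-{2-[(2RS)-1-tert-butoxy-1-oxopropan-2-yl]-3,4,6-trimethoxy-5-(propan-2-yl)phenyl}-3-[(tert-butyldimethylsilyl)oxy]propanoate (C10 epimers) | COC(=O)C[C@@H](O[Si](C)(C)C(C)(C)C)c1c(C(C)C(=O)OC(C)(C)C)c(OC)c(OC)c(C(C)C)c1OC | intermediate
14 | tert-butyl (2RS)-2-{2-[(1R)-1-[(tert-butyldimethylsilyl)oxy]-3-oxopropyl]-3,5,6-trimethoxy-4-(propan-2-yl)phenyl}propanoate | O=CC[C@@H](O[Si](C)(C)C(C)(C)C)c1c(C(C)C(=O)OC(C)(C)C)c(OC)c(OC)c(C(C)C)c1OC | intermediate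
15 | methyl 2-[bis(2,2,2-trifluoroethoxy)phosphoryl]propanoate | COC(=O)C(C)P(=O)(OCC(F)(F)F)OCC(F)(F)F | starting material
16 | potassium carbanion of phosphonate 15 | COC(=O)[C-](C)P(=O)(OCC(F)(F)F)OCC(F)(F)F.[K+] | intermediate (not isolated)
17 | tert-butyl (2RS)-2-{2-[(1R,3Z)-1-[(tert-butyldimethylsilyl)oxy]-5-methoxy-4-methyl-5-oxopent-3-en-1-yl]-3,5,6-trimethoxy-4-(propan-2-yl)phenyl}propanoate | COC(=O)/C(C)=C\C[C@@H](O[Si](C)(C)C(C)(C)C)c1c(C(C)C(=O)OC(C)(C)C)c(OC)c(OC)c(C(C)C)c1OC | intermediate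
18 | tert-butyl (2RS)-2-{2-[(1R,3Z)-1-[(tert-butyldimethylsilyl)oxy]-5-hydroxy-4-methylpent-3-en-1-yl]-3,5,6-trimethoxy-4-(propan-2-yl)phenyl}propanoate | OC/C(C)=C\C[C@@H](O[Si](C)(C)C(C)(C)C)c1c(C(C)C(=O)OC(C)(C)C)c(OC)c(OC)c(C(C)C)c1OC | intermediate
19 | trimethylsilyl ester and C18 trimethylsilyl ether of acid 20 | C[Si](C)(C)OC/C(C)=C\C[C@@H](O[Si](C)(C)C(C)(C)C)c1c(C(C)C(=O)O[Si](C)(C)C)c(OC)c(OC)c(C(C)C)c1OC | intermediate (not isolated)
20 | (2RS)-2-{2-[(1R,3Z)-1-[(tert-butyldimethylsilyl)oxy]-5-hydroxy-4-methylpent-3-en-1-yl]-3,5,6-trimethoxy-4-(propan-2-yl)phenyl}propanoic acid | OC/C(C)=C\C[C@@H](O[Si](C)(C)C(C)(C)C)c1c(C(C)C(=O)O)c(OC)c(OC)c(C(C)C)c1OC | intermediate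
21 | mixed anhydride of acid 20 with 2,4,6-trichlorobenzoic acid | OC/C(C)=C\C[C@@H](O[Si](C)(C)C(C)(C)C)c1c(C(C)C(=O)OC(=O)c2c(Cl)cc(Cl)cc2Cl)c(OC)c(OC)c(C(C)C)c1OC | intermediate (not isolated)
22 | (5Z,8R)-8-[(tert-butyldimethylsilyl)oxy]-9,11,12-trimethoxy-1,5-dimethyl-10-(propan-2-yl)-1,4,7,8-tetrahydro-3-benzoxecin-2-one (C10 epimers) | C/C1=C/C[C@@H](O[Si](C)(C)C(C)(C)C)c2c(OC)c(C(C)C)c(OC)c(OC)c2C(C)C(=O)OC1 | intermediate
23 | potassium enolate of lactone 22 (C9 and ring oxygen cis on C10=C1) | C/C1=C/C[C@@H](O[Si](C)(C)C(C)(C)C)c2c(OC)c(C(C)C)c(OC)c(OC)c2/C(C)=C(/[O-])OC1.[K+] | intermediate (not isolated)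
24 | cyclic trimethylsilyl ketene acetal of lactone 22 (C9 and ring oxygen cis on C10=C1) | C/C1=C/C[C@@H](O[Si](C)(C)C(C)(C)C)c2c(OC)c(C(C)C)c(OC)c(OC)c2/C(C)=C(/O[Si](C)(C)C)OC1 | intermediate (not isolated)
25 | trimethylsilyl ester of acid 26 | C=C(C)[C@@H]1C[C@@H](O[Si](C)(C)C(C)(C)C)c2c(OC)c(C(C)C)c(OC)c(OC)c2[C@]1(C)C(=O)O[Si](C)(C)C | intermediate (not isolated)
26 | (1R,2S,4R)-4-[(tert-butyldimethylsilyl)oxy]-5,7,8-trimethoxy-1-methyl-6-(propan-2-yl)-2-(prop-1-en-2-yl)-1,2,3,4-tetrahydronaphthalene-1-carboxylic acid | C=C(C)[C@@H]1C[C@@H](O[Si](C)(C)C(C)(C)C)c2c(OC)c(C(C)C)c(OC)c(OC)c2[C@]1(C)C(=O)O | intermediate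
27 | [(1R,2S,4R)-4-[(tert-butyldimethylsilyl)oxy]-5,7,8-trimethoxy-1-methyl-6-(propan-2-yl)-2-(prop-1-en-2-yl)-1,2,3,4-tetrahydronaphthalen-1-yl]methanol | C=C(C)[C@@H]1C[C@@H](O[Si](C)(C)C(C)(C)C)c2c(OC)c(C(C)C)c(OC)c(OC)c2[C@]1(C)CO | intermediate
28 | (1R,2S,4R)-4-[(tert-butyldimethylsilyl)oxy]-5,7,8-trimethoxy-1-methyl-6-(propan-2-yl)-2-(prop-1-en-2-yl)-1,2,3,4-tetrahydronaphthalene-1-carbaldehyde | C=C(C)[C@@H]1C[C@@H](O[Si](C)(C)C(C)(C)C)c2c(OC)c(C(C)C)c(OC)c(OC)c2[C@]1(C)C=O | intermediate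
29 | trimethyl phosphonoacetate | COC(=O)CP(=O)(OC)OC | starting material
30 | sodium carbanion of phosphonate 29 | COC(=O)[CH-]P(=O)(OC)OC.[Na+] | intermediate (not isolated)
31 | methyl (2E)-3-[(1R,2S,4R)-4-[(tert-butyldimethylsilyl)oxy]-5,7,8-trimethoxy-1-methyl-6-(propan-2-yl)-2-(prop-1-en-2-yl)-1,2,3,4-tetrahydronaphthalen-1-yl]prop-2-enoate | C=C(C)[C@@H]1C[C@@H](O[Si](C)(C)C(C)(C)C)c2c(OC)c(C(C)C)c(OC)c(OC)c2[C@]1(C)/C=C/C(=O)OC | intermediate
32 | methyl 3-[(1R,2S,4R)-4-[(tert-butyldimethylsilyl)oxy]-5,7,8-trimethoxy-1-methyl-6-(propan-2-yl)-2-(prop-1-en-2-yl)-1,2,3,4-tetrahydronaphthalen-1-yl]propanoate | C=C(C)[C@@H]1C[C@@H](O[Si](C)(C)C(C)(C)C)c2c(OC)c(C(C)C)c(OC)c(OC)c2[C@]1(C)CCC(=O)OC | intermediate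
33 | methyl 3-[(1R,2S,4R)-4-hydroxy-5,7,8-trimethoxy-1-methyl-6-(propan-2-yl)-2-(prop-1-en-2-yl)-1,2,3,4-tetrahydronaphthalen-1-yl]propanoate | C=C(C)[C@@H]1C[C@@H](O)c2c(OC)c(C(C)C)c(OC)c(OC)c2[C@]1(C)CCC(=O)OC | intermediate
34 | methyl 3-[(1R,2S)-5,7,8-trimethoxy-1-methyl-4-oxo-6-(propan-2-yl)-2-(prop-1-en-2-yl)-1,2,3,4-tetrahydronaphthalen-1-yl]propanoate | C=C(C)[C@@H]1CC(=O)c2c(OC)c(C(C)C)c(OC)c(OC)c2[C@]1(C)CCC(=O)OC | intermediate
35 | 3-[(1R,2S)-5,7-dihydroxy-8-methoxy-1-methyl-4-oxo-6-(propan-2-yl)-2-(prop-1-en-2-yl)-1,2,3,4-tetrahydronaphthalen-1-yl]propanoic acid | C=C(C)[C@@H]1CC(=O)c2c(O)c(C(C)C)c(O)c(OC)c2[C@]1(C)CCC(=O)O | intermediate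
36 | 3-[(1R,2S)-7-hydroxy-1-methyl-4,5,8-trioxo-6-(propan-2-yl)-2-(prop-1-en-2-yl)-1,2,3,4,5,8-hexahydronaphthalen-1-yl]propanoic acid | C=C(C)[C@@H]1CC(=O)C2=C(C(=O)C(O)=C(C(C)C)C2=O)[C@]1(C)CCC(=O)O | intermediate
37 | 3-[(1R,2S)-5,7,8-trihydroxy-1-methyl-4-oxo-6-(propan-2-yl)-2-(prop-1-en-2-yl)-1,2,3,4-tetrahydronaphthalen-1-yl]propanoic acid | C=C(C)[C@@H]1CC(=O)c2c(O)c(C(C)C)c(O)c(O)c2[C@]1(C)CCC(=O)O | target

**Step count and risks**

Total step count: 22. Longest linear sequence: 22 steps, from 1,2,4-trimethoxybenzene (1) to 37.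

The three steps most likely to fail:

Step 13. The hindered silyl ketene acetal may decay (ketene formation, C-silylation) before the strained boat transition state is reached, or the facial selectivity relative to C7 may be poor. Fallback: a palladium-catalysed intramolecular allylic alkylation (Tsuji–Trost) forms the same C5–C10 bond from the open chain. It sets out from 18, which with methyl chloroformate and pyridine in CH2Cl2 should give the allylic methyl carbonate F1. Treatment of F1 with Pd(PPh3)4 and NaN(SiMe3)2 in THF should ionise the carbonate, and the α-aryl ester enolate should attack the C5 terminus of the allyl unit (six-membered ring rather than eight) to give the tert-butyl ester F2. The C1/C4 relationship is then no longer ring-enforced, so the (1R,2S,4R) isomer would have to be separated. LiAlH4 in refluxing THF reduces F2 to alcohol 27, where the route is rejoined.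

Step 12. Oligomerisation may outrun closure of the medium ring, and acyl transfer may go to the wrong carbonyl of the mixed anhydride because the α-aryl acid is hindered. Fallback: the ring is closed by O-alkylation, with the carboxylate as nucleophile, so the hindered acyl carbon is never attacked. It sets out from 18, which with MsCl, LiCl and 2,4,6-collidine in DMF at 0 °C should give the allylic chloride F3. Cleavage of the tert-butyl ester as in step 11 (Me3SiOTf, 2,6-lutidine, then water) gives the chloro acid F4. Slow addition of F4 to Cs2CO3 in DMF at 50 °C under high dilution should close the ring by SN2 displacement of chloride and return lactone 22.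

Step 7. Transmetalation and reductive elimination may be slow at the doubly ortho-substituted aryl–palladium centre, so that the bromide is simply reduced. Fallback: the C9–C10 bond is made by Suzuki–Miyaura coupling and the acid oxidation level is set afterwards. It sets out from 10, which with isopropenylboronic acid pinacol ester, Pd(OAc)2, 2-dicyclohexylphosphino-2',6'-dimethoxybiphenyl and K3PO4 in toluene at 80 °C should give the isopropenyl arene F5. Hydroboration with 9-BBN and oxidation with NaBO3·4H2O gives the primary alcohol F6. TEMPO with PhI(OAc)2 in aqueous MeCN oxidises F6 to the acid F7. Esterification of F7 with di-tert-butyl dicarbonate, DMAP and tert-butanol returns diester 13.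

Further compounds
F1 | step 13 | tert-butyl (2RS)-2-{2-[(1R,3Z)-1-[(tert-butyldimethylsilyl)oxy]-5-[(methoxycarbonyl)oxy]-4-methylpent-3-en-1-yl]-3,5,6-trimethoxy-4-(propan-2-yl)phenyl}propanoate | COC(=O)OC/C(C)=C\C[C@@H](O[Si](C)(C)C(C)(C)C)c1c(C(C)C(=O)OC(C)(C)C)c(OC)c(OC)c(C(C)C)c1OC
F2 | step 13 | tert-butyl (1R,2S,4R)-4-[(tert-butyldimethylsilyl)oxy]-5,7,8-trimethoxy-1-methyl-6-(propan-2-yl)-2-(prop-1-en-2-yl)-1,2,3,4-tetrahydronaphthalene-1-carboxylate | C=C(C)[C@@H]1C[C@@H](O[Si](C)(C)C(C)(C)C)c2c(OC)c(C(C)C)c(OC)c(OC)c2[C@]1(C)C(=O)OC(C)(C)C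
F3 | step 12 | tert-butyl (2RS)-2-{2-[(1R,3Z)-1-[(tert-butyldimethylsilyl)oxy]-5-chloro-4-methylpent-3-en-1-yl]-3,5,6-trimethoxy-4-(propan-2-yl)phenyl}propanoate | ClC/C(C)=C\C[C@@H](O[Si](C)(C)C(C)(C)C)c1c(C(C)C(=O)OC(C)(C)C)c(OC)c(OC)c(C(C)C)c1OC
F4 | step 12 | (2RS)-2-{2-[(1R,3Z)-1-[(tert-butyldimethylsilyl)oxy]-5-chloro-4-methylpent-3-en-1-yl]-3,5,6-trimethoxy-4-(propan-2-yl)phenyl}propanoic acid | ClC/C(C)=C\C[C@@H](O[Si](C)(C)C(C)(C)C)c1c(C(C)C(=O)O)c(OC)c(OC)c(C(C)C)c1OC
F5 | step 7 | methyl (3R)-3-[(tert-butyldimethylsilyl)oxy]-3-[3,4,6-trimethoxy-5-(propan-2-yl)-2-(prop-1-en-2-yl)phenyl]propanoate | COC(=O)C[C@@H](O[Si](C)(C)C(C)(C)C)c1c(C(C)=C)c(OC)c(OC)c(C(C)C)c1OC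
F6 | step 7 | methyl (3R)-3-[(tert-butyldimethylsilyl)oxy]-3-{2-[(2RS)-1-hydroxypropan-2-yl]-3,4,6-trimethoxy-5-(propan-2-yl)phenyl}propanoate | COC(=O)C[C@@H](O[Si](C)(C)C(C)(C)C)c1c(C(C)CO)c(OC)c(OC)c(C(C)C)c1OC
F7 | step 7 | (2RS)-2-{2-[(1R)-1-[(tert-butyldimethylsilyl)oxy]-3-methoxy-3-oxopropyl]-3,5,6-trimethoxy-4-(propan-2-yl)phenyl}propanoic acid | COC(=O)C[C@@H](O[Si](C)(C)C(C)(C)C)c1c(C(C)C(=O)O)c(OC)c(OC)c(C(C)C)c1OC
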